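## The problem

CNP0532721.0 (22) is a diaryl ether without any stereocentre. Ring A (C-1 to C-6) is a methyl benzoate whose ester carbon C-1 lies between a free phenol at C-2 and the ether oxygen at C-6, with a methyl group at C-4. Ring B (C-1′ to C-6′) carries the ether oxygen at C-1′, a hydroxymethyl group at C-2′, a methoxy group at C-4′ and a prenyl ether at C-6′, with hydrogens at C-3′ and C-5′.

The bridge is the central difficulty. C-1′ is flanked on both sides and C-6 by the ester, so a late coupling of two finished arenes would have to join a di-ortho-substituted, electron-rich carbon that nothing activates for nucleophilic aromatic substitution. Ring B also bears four different substituents in a 1,2,4,6 array that no inexpensive arene offers.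

With no stereocentre, the only stereochemical variable is the geometry of an olefin carried into a ring-forming step. The prenyl aryl ether is the fragile group: acid cleaves it, heat invites a Claisen shift, and reductants or oxidants attack the alkene. The benzylic alcohol, the chelated phenol and the methyl ester must also survive. The ester lies within reach of the C-6′ oxygen and of the C-2′ hydroxymethyl group (seven- and eight-membered lactones), so strongly basic or dehydrating conditions late in the route are excluded.

The feature that opens a way is the oxygen pattern of ring B. C-4′ and C-6′ are meta oxygens with C-5′–H between them and a hydrogen at C-3′, that is, a resorcinol monoether. The four-carbon unit C-6′/C-3′/C-2′/C-1′ can come from a vinylketene and the two-carbon unit C-5′/C-4′ from an alkoxyalkyne. C-1′ can therefore receive the ring A oxygen while it is still an unhindered vinylic carbon.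

## Retrosynthesis

**22 to 20 and 21.** The prenyl O–CH2 bond is cut last. Placing the alkylation at the end keeps the prenyl ether away from every acidic, photochemical and ketene-forming step. Triol 20 differs from the target only by this group. The forward reaction must alkylate the C-6′ phenol of 20 with prenyl bromide 21 and leave the ester-chelated C-2 phenol and the benzylic alcohol untouched.

**20 to 19.** The two protecting groups of 19 are removed together. A methoxymethyl ether on the C-2 oxygen and a tert-butyldimethylsilyl ether on the C-2′ hydroxymethyl group are both acid-labile, so one step strips both while no prenyl ether is yet present. They are needed earlier because neither the acid chloride nor the ketenes tolerate a free hydroxyl.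

**19 to 10 and 14 (key disconnection).** Ring B is opened at C-5′–C-6′, C-3′–C-4′ and C-1′–C-6′, and the C-2′–C-3′ bond is traced back to a 1,2-shift. This leads to aryloxyvinyl diazoketone 10 and methoxyethyne 14. The neighbouring cut, the diaryl ether C–O bond, would require coupling at a doubly ortho-substituted carbon. In the chosen cut that bond already exists as a vinyl ether before ring B is made. Precursor 10 is acyclic on the ring B side and 14 has three heavy atoms besides oxygen. The forward cascade (via 15, 16, 17 and 18) must give one regiochemistry in the ketene–alkyne union and must tolerate the ring A ester and both protecting groups.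

**14 to 11.** Methoxyethyne is volatile and is traced to chloroacetaldehyde dimethyl acetal 11 by loss of methanol and hydrogen chloride. The forward reaction is a double elimination with a strong amide base.

**10 to 8 and 7.** The bond between the carbonyl carbon (future C-6′) and the diazo carbon (future C-3′) is cut by C-acylation of a diazoalkane with the acid chloride 9 of acid 8. Acid 8 comes from diester 7 by hydrolysis of the acrylate ester alone. This is preferred to routes through a methyl ketone because it adds the fewest steps. It asks that the hindered ring A ester stay inert and that the donor-substituted double bond not act as a dipolarophile.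

**7 to 2 and 6.** The vinylic C-1′–O bond is cut, giving phenol 2 and β-bromoacrylate 6. Cutting the aryl–O bond instead would demand substitution on ring A next to its ester. The vinylic carbon of 6 is a vinylogous acyl bromide and accepts a phenoxide by addition–elimination. The forward reaction must give the geometry in which the aryloxy group is trans to the carbonyl.

**6 to 4 and 3; 2 to 1.** Bromide 6 is traced through dibromide 5 to silyl ether 4 and to methyl 2-(hydroxymethyl)acrylate 3, which already holds C-1′, C-2′, the hydroxymethyl carbon and the future C-6′. Phenol 2 is the mono-methoxymethyl ether of the symmetric diol 1, so no regiochemical question arises.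

## Roads not taken

**Alternative 1:** Ring B would be cut at C-1′–C-2′ and C-2′–C-3′. The precursor is the α-aryloxy enone A2, in which the O-CH2 group is C-1′, the ketone C-6′ and the vinylogous methyl group C-3′. In the forward step a magnesium Lewis acid with an amine base would C-acylate C-1′ with an activated dimethoxyacetic acid derivative. A stronger base would then condense C-3′ onto the new ketone and aromatise to acetal A1.

- Merits: cheap acyclic inputs, no diazo compound, no light, no volatile alkyne, and possibly no protection of ring A. In reagent safety and ease of scale-up this road is better than the chosen one.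
- Weak points: a carbanion at C-1′ can attack the ring A ester and close a five-membered benzofuranone, the classical fate of such aryloxy ketones ortho to an ester. After acylation C-1′ lies between two carbonyls, so under the base needed for the aldol step the new ketone is buried in a diketone enolate and loses electrophilicity, while the far less acidic C-3′ methyl must be deprotonated. O-acylation and acylation at C-5′ compete. A1 still needs acetal hydrolysis and aldehyde reduction before prenylation.
- Comparison: the chosen plan sets against the better reagents a key step whose bond-forming sites are fixed by polarity and not by competition among acidic positions. It never places a carbanion beside the ring A ester, and it delivers C-2′ at the alcohol oxidation level.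

**Alternative 2:** The cut is at the C-6–O bond and the C-1–carboxyl bond of ring A. A fluoride source would release aryne A5 from silyl triflate A4. The phenoxide of the complete ring B phenol A6 would add at C-6, and the aryl anion at C-1 would be trapped by carbon dioxide (A7) to give acid A3.

- Merits: high convergence, the hindered ether bond and the carboxyl group in one operation, regiochemistry steered by the oxygen substituent next to the aryne, and no photochemistry.
- Weak points: A6 is a 2,6-disubstituted phenol that itself needs a multi-step synthesis of the awkward ring B pattern, and A4 is a further multi-step arene. Three-component capture with so hindered a phenoxide is not secured: protonation of the aryl anion would give the decarboxy ether, and A7 can reversibly bind the phenoxide. A3 still needs esterification and two deprotections in the presence of the prenyl ether.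
- Comparison: this road is better in convergence. The chosen plan sets against it that only one arene (1) is bought and ring B arises from acyclic pieces in the step that also completes the ether, and that the prenyl group enters after all acid treatment.

**Alternative 3:** Ring A would be cut at C-1–C-2 and C-5–C-6. Ketene acetal diene A9 would add to aryloxypropiolate A10 and lose a silanol to give A8.

- Merits: A8 is a single desilylation away from 22. The free C-2 phenol and the ester arise in place, and the polarity of diene and alkyne is matched. If A10 were in hand, this would be the shortest endgame and better than the chosen one in that respect.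
- Weak points: A10 is an ester-bearing ynol ether of the hindered phenol A6. Its preparation needs the whole ring B synthesis and then a strong-base alkynyl ether construction. The donor oxygen on the alkyne offsets the ester, so the dienophile is deactivated and shielded. The heat such a cycloaddition may need endangers the prenyl aryl ether (Claisen shift) and the hydrolytically sensitive A9.
- Comparison: the chosen plan sets against the shorter endgame that it builds the hard ring (B) and buys the easy one (A), and that the prenyl ether never meets heat.

Key step: step 8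

Remark on the chemistry: methoxyethyne 14 boils near room temperature and is assumed to be made and distilled directly before use; 1, 3, 11 and 21 are taken as catalogue compounds.

## Route

Step 1
Reactants: 1 methyl 2,6-dihydroxy-4-methylbenzoate
Product: 2 methyl 2-hydroxy-6-(methoxymethoxy)-4-methylbenzoate
Conditions: MOMCl (1.05 equiv), iPr2NEt, CH2Cl2, 0 °C → rt
Reagents that add atoms: chloromethyl methyl ether, COCCl
Why: O-alkylation of a phenol with a chloromethyl ether; 1 is symmetric, so only one mono-ether exists, and the remaining hydroxyl is held in a hydrogen bond to the ester carbonyl, which slows a second alkylation.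

Step 2
Reactants: 3 methyl 2-(hydroxymethyl)acrylate
Product: 4 methyl 2-{[(tert-butyldimethylsilyl)oxy]methyl}acrylate
Conditions: TBSCl, imidazole, CH2Cl2, 0 °C → rt
Reagents that add atoms: tert-butyldimethylsilyl chloride, CC(C)(C)[Si](C)(C)Cl
Why: Standard silylation of a primary alcohol; it removes the hydroxyl that could close onto the bromides of step 3 and would later quench the acid chloride and the ketenes.

Step 3
Reactants: 4 methyl 2-{[(tert-butyldimethylsilyl)oxy]methyl}acrylate
Product: 6 methyl (E)-3-bromo-2-{[(tert-butyldimethylsilyl)oxy]methyl}acrylate, via 2,3-dibromo ester 5 (not isolated)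
Conditions: Br2, CH2Cl2, 0 °C; then DBU, 0 °C → rt
Reagents that add atoms: bromine, BrBr
Why: Bromine addition to the 1,1-disubstituted acrylate followed by E2 dehydrobromination, as in the conversion of methacrylates into 3-bromomethacrylates; the tertiary α-bromide should leave with a hydrogen of the CH2Br group, the more acidic β-hydrogen, and the E isomer (bromine trans to the ester) is expected to predominate, although either isomer would serve in step 4.

Step 4
Reactants: 2 methyl 2-hydroxy-6-(methoxymethoxy)-4-methylbenzoate, 6 methyl (E)-3-bromo-2-{[(tert-butyldimethylsilyl)oxy]methyl}acrylate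
Product: 7 methyl 2-{[(1E)-2-{[(tert-butyldimethylsilyl)oxy]methyl}-3-methoxy-3-oxoprop-1-en-1-yl]oxy}-6-(methoxymethoxy)-4-methylbenzoate
Conditions: Cs2CO3, DMF, 50 °C
Reagents that add atoms: none
Why: Nucleophilic vinylic substitution by addition–elimination: the phenoxide adds to the β-carbon and the resulting ester enolate expels bromide; the E product (aryloxy trans to the ester) is both the retention product and the thermodynamically preferred β-aryloxyacrylate.

Step 5
Reactants: 7 methyl 2-{[(1E)-2-{[(tert-butyldimethylsilyl)oxy]methyl}-3-methoxy-3-oxoprop-1-en-1-yl]oxy}-6-(methoxymethoxy)-4-methylbenzoate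
Product: 8 (2E)-2-{[(tert-butyldimethylsilyl)oxy]methyl}-3-[2-(methoxycarbonyl)-3-(methoxymethoxy)-5-methylphenoxy]prop-2-enoic acid
Conditions: LiOH·H2O, THF/H2O, 0 °C → rt; then cold 1 M HCl to pH 4
Reagents that add atoms: lithium hydroxide monohydrate, [Li+].[OH-].O
Why: Saponification of the only accessible ester, since the ring A ester is shielded by two ortho oxygen substituents; β-aryloxyacrylic esters are known to hydrolyse to the acids with the aryloxy group intact, and no alcohol cosolvent is used so that no alkoxide can exchange with it.

Step 6
Reactants: 8 (2E)-2-{[(tert-butyldimethylsilyl)oxy]methyl}-3-[2-(methoxycarbonyl)-3-(methoxymethoxy)-5-methylphenoxy]prop-2-enoic acid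
Product: 10 methyl 2-{[(1E)-2-{[(tert-butyldimethylsilyl)oxy]methyl}-4-diazo-3-oxobut-1-en-1-yl]oxy}-6-(methoxymethoxy)-4-methylbenzoate, via acid chloride 9 (not isolated)
Conditions: 1-chloro-N,N,2-trimethylprop-1-en-1-amine, CH2Cl2, 0 °C → rt; then CH2N2 (3 equiv), Et2O, 0 °C
Reagents that add atoms: diazomethane, C=[N+]=[N-]
Why: Neutral acid chloride formation, then acylation of diazomethane (first half of an Arndt–Eistert sequence); no HCl is released onto the silyl and methoxymethyl ethers, the α-carbon has no hydrogen from which a ketene could form, and the trisubstituted, donor-substituted C=C is a poor dipolarophile, so pyrazoline formation should not compete.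

Step 7
Reactants: 11 chloroacetaldehyde dimethyl acetal (2-chloro-1,1-dimethoxyethane)
Product: 14 methoxyethyne, via 2-chlorovinyl methyl ether 12 (not isolated), via sodium methoxyethynide 13 (not isolated)
Conditions: NaNH2 (3 equiv), liquid NH3, −33 °C; then sat. aq. NaCl, −70 °C → rt, distilled into a cold trap
Reagents that add atoms: none
Why: Double β-elimination (methanol, then HCl) to the alkynyl ether, which is held as its sodium acetylide until the aqueous quench; this is the standard preparation of the lower 1-alkoxyalkynes from chloroacetaldehyde acetals.

Step 8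
Reactants: 10 methyl 2-{[(1E)-2-{[(tert-butyldimethylsilyl)oxy]methyl}-4-diazo-3-oxobut-1-en-1-yl]oxy}-6-(methoxymethoxy)-4-methylbenzoate, 14 methoxyethyne
Product: 19 methyl 2-(2-{[(tert-butyldimethylsilyl)oxy]methyl}-6-hydroxy-4-methoxyphenoxy)-6-(methoxymethoxy)-4-methylbenzoate, via vinylketene 15 (not isolated), via 4-vinylcyclobutenone 16 (not isolated), via dienylketene 17 (not isolated), via cyclohexadienone 18 (not isolated)
Conditions: 14 (4 equiv), hν (300 nm), ClCH2CH2Cl, 20 °C, quartz tube; then 80 °C, sealed
Reagents that add atoms: none
Why: Light expels N2 from 10 and the alkenyl group shifts from the carbonyl carbon to the former diazo carbon (photochemical Wolff rearrangement), so the carbonyl carbon becomes the ketene carbon of 15 (future C-6′) and the diazo carbon becomes C-3′, now bonded to C-2′. Ketene 15 and ynol ether 14 then combine in a polar, stepwise [2+2] cycloaddition in which the unsubstituted, nucleophilic alkyne carbon attacks the ketene carbon (C-5′–C-6′) and the oxocarbenium carbon closes onto the enolate carbon (C-3′–C-4′), giving the four-membered 3-methoxy-4-alkenylcyclobutenone 16. Continued irradiation or the 80 °C stage opens 16 by four-electron conrotatory electrocyclic cleavage of the C-3′–C-6′ bond to dienylketene 17, and a six-electron disrotatory electrocyclisation joins C-6′ to C-1′, closing ring B as dienone 18, which enolises to phenol 19. The closest known reaction type is the Danheiser benzannulation of α,β-unsaturated diazoketones with alkoxy- and silyloxyalkynes, which gives resorcinol monoethers with exactly this placement of OH, H, OR and H. No lasting stereocentre is created, because the sp3 carbons of 16 and 18 are erased by ring opening and tautomerisation. The step needs regiocontrol in the [2+2] event, and the matched polarity of the ketene (electrophilic at the carbonyl carbon) and the ynol ether (nucleophilic at its CH terminus) secures it, so that the methoxy group ends up meta to the new hydroxyl with C-5′–H between them. The E geometry of 10 places the aryloxy group on the outside of the closing triene terminus, and because cyclobutenone opening is reversible both rotational outcomes at C-3′ drain into the cyclisable form of 17. The methoxymethyl and silyl ethers leave no hydroxyl that could add to the ketenes, and the excess of 14 is meant to let cycloaddition outrun ketene dimerisation and acylation of the phenol that accumulates.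

Step 9
Reactants: 19 methyl 2-(2-{[(tert-butyldimethylsilyl)oxy]methyl}-6-hydroxy-4-methoxyphenoxy)-6-(methoxymethoxy)-4-methylbenzoate
Product: 20 methyl 2-hydroxy-6-[2-hydroxy-6-(hydroxymethyl)-4-methoxyphenoxy]-4-methylbenzoate
Conditions: HCl (1 M in MeOH), 20–40 °C
Reagents that add atoms: none
Why: Acid-catalysed methanolysis removes the primary silyl ether and the phenolic methoxymethyl acetal (the latter helped by the neighbouring ester) in one operation; the benzylic position has only a weakly donating ortho aryloxy group, so ionisation is not expected, and methanol as solvent keeps the methyl ester and disfavours lactone formation.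

Step 10
Reactants: 20 methyl 2-hydroxy-6-[2-hydroxy-6-(hydroxymethyl)-4-methoxyphenoxy]-4-methylbenzoate, 21 prenyl bromide (1-bromo-3-methylbut-2-ene)
Product: 22 methyl 2-hydroxy-6-{2-(hydroxymethyl)-4-methoxy-6-[(3-methylbut-2-en-1-yl)oxy]phenoxy}-4-methylbenzoate (CNP0532721.0)
Conditions: K2CO3 (1.2 equiv), 21 (1.05 equiv), acetone, rt
Reagents that add atoms: none
Why: Williamson ether synthesis; the C-6′ phenoxide should be the only site alkylated at room temperature, because the C-2 hydroxyl is chelated to the ester carbonyl and the benzylic alcohol is not deprotonated by carbonate, the selectivity long used to alkylate free phenols beside salicylate-type ones.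

## Compound list

1 | methyl 2,6-dihydroxy-4-methylbenzoate | COC(=O)c1c(O)cc(C)cc1O | starting material
2 | methyl 2-hydroxy-6-(methoxymethoxy)-4-methylbenzoate | COC(=O)c1c(OCOC)cc(C)cc1O | intermediate
3 | methyl 2-(hydroxymethyl)acrylate | C=C(CO)C(=O)OC | starting material
4 | methyl 2-{[(tert-butyldimethylsilyl)oxy]methyl}acrylate | C=C(CO[Si](C)(C)C(C)(C)C)C(=O)OC | intermediate
5 | methyl 2,3-dibromo-2-{[(tert-butyldimethylsilyl)oxy]methyl}propanoate (racemic) | BrCC(Br)(CO[Si](C)(C)C(C)(C)C)C(=O)OC | intermediate
6 | methyl (E)-3-bromo-2-{[(tert-butyldimethylsilyl)oxy]methyl}acrylate | Br/C=C(\CO[Si](C)(C)C(C)(C)C)C(=O)OC | intermediate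
7 | methyl 2-{[(1E)-2-{[(tert-butyldimethylsilyl)oxy]methyl}-3-methoxy-3-oxoprop-1-en-1-yl]oxy}-6-(methoxymethoxy)-4-methylbenzoate | COC(=O)c1c(OCOC)cc(C)cc1O/C=C(\CO[Si](C)(C)C(C)(C)C)C(=O)OC | intermediate
8 | (2E)-2-{[(tert-butyldimethylsilyl)oxy]methyl}-3-[2-(methoxycarbonyl)-3-(methoxymethoxy)-5-methylphenoxy]prop-2-enoic acid | COC(=O)c1c(OCOC)cc(C)cc1O/C=C(\CO[Si](C)(C)C(C)(C)C)C(=O)O | intermediate
9 | (2E)-2-{[(tert-butyldimethylsilyl)oxy]methyl}-3-[2-(methoxycarbonyl)-3-(methoxymethoxy)-5-methylphenoxy]prop-2-enoyl chloride | COC(=O)c1c(OCOC)cc(C)cc1O/C=C(\CO[Si](C)(C)C(C)(C)C)C(Cl)=O | intermediate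
10 | methyl 2-{[(1E)-2-{[(tert-butyldimethylsilyl)oxy]methyl}-4-diazo-3-oxobut-1-en-1-yl]oxy}-6-(methoxymethoxy)-4-methylbenzoate | COC(=O)c1c(OCOC)cc(C)cc1O/C=C(\CO[Si](C)(C)C(C)(C)C)C(=O)C=[N+]=[N-] | intermediate
11 | chloroacetaldehyde dimethyl acetal (2-chloro-1,1-dimethoxyethane) | COC(CCl)OC | starting material
12 | 2-chlorovinyl methyl ether (1-chloro-2-methoxyethene, E/Z mixture) | COC=CCl | intermediate
13 | sodium methoxyethynide | [Na+].[C-]#COC | intermediate
14 | methoxyethyne | C#COC | intermediate
15 | methyl 2-[(2-{[(tert-butyldimethylsilyl)oxy]methyl}-4-oxobuta-1,3-dien-1-yl)oxy]-6-(methoxymethoxy)-4-methylbenzoate (vinylketene, aryloxy cis to the silyloxymethyl group) | COC(=O)c1c(OCOC)cc(C)cc1O/C=C(\CO[Si](C)(C)C(C)(C)C)C=C=O | intermediate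
16 | methyl 2-{[3-{[(tert-butyldimethylsilyl)oxy]}-2-(2-methoxy-4-oxocyclobut-2-en-1-yl)prop-1-en-1-yl]oxy}-6-(methoxymethoxy)-4-methylbenzoate (racemic, aryloxy cis to the silyloxymethyl group) | COC(=O)c1c(OCOC)cc(C)cc1O/C=C(\CO[Si](C)(C)C(C)(C)C)C1C(=O)C=C1OC | intermediate
17 | methyl 2-[(2-{[(tert-butyldimethylsilyl)oxy]methyl}-4-methoxy-6-oxohexa-1,3,5-trien-1-yl)oxy]-6-(methoxymethoxy)-4-methylbenzoate (dienylketene, ketene arm and aryloxyvinyl arm cis across the central C=C) | COC(=O)c1c(OCOC)cc(C)cc1O/C=C(\CO[Si](C)(C)C(C)(C)C)/C=C(OC)\C=C=O | intermediate
18 | methyl 2-[(2-{[(tert-butyldimethylsilyl)oxy]methyl}-4-methoxy-6-oxocyclohexa-2,4-dien-1-yl)oxy]-6-(methoxymethoxy)-4-methylbenzoate (racemic) | COC(=O)c1c(OCOC)cc(C)cc1OC1C(=O)C=C(OC)C=C1CO[Si](C)(C)C(C)(C)C | intermediate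
19 | methyl 2-(2-{[(tert-butyldimethylsilyl)oxy]methyl}-6-hydroxy-4-methoxyphenoxy)-6-(methoxymethoxy)-4-methylbenzoate | COC(=O)c1c(OCOC)cc(C)cc1Oc1c(CO[Si](C)(C)C(C)(C)C)cc(OC)cc1O | intermediate
20 | methyl 2-hydroxy-6-[2-hydroxy-6-(hydroxymethyl)-4-methoxyphenoxy]-4-methylbenzoate | COC(=O)c1c(O)cc(C)cc1Oc1c(CO)cc(OC)cc1O | intermediate
21 | prenyl bromide (1-bromo-3-methylbut-2-ene) | CC(C)=CCBr | starting material
22 | methyl 2-hydroxy-6-{2-(hydroxymethyl)-4-methoxy-6-[(3-methylbut-2-en-1-yl)oxy]phenoxy}-4-methylbenzoate (CNP0532721.0) | COC(=O)c1c(O)cc(C)cc1Oc1c(CO)cc(OC)cc1OCC=C(C)C | target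

## Step count and least certain steps

Total: 10 steps. Longest linear sequence: 8 steps (steps 2, 3, 4, 5, 6, 8, 9 and 10, from 3).

**Step 8 (key step).** The most likely failure is loss of vinylketene 15 before it meets the alkyne. It can dimerise, acylate the phenol that accumulates, or be degraded photochemically through the aryloxy enone chromophore. Evaporation or polymerisation of the low-boiling alkyne would make this worse. Wrong regiochemistry is the less likely problem.

The fallback makes the same ketene in the dark. It sets out from 10: a Wolff rearrangement with PhCO2Ag and Et3N in aqueous THF should give the homologous 4-aryloxy-3-(silyloxymethyl)but-3-enoic acid F1. The chloroenamine of step 6 converts F1 into its acid chloride F2. Slow addition of Et3N to F2 and an excess of 14 in toluene at 60–80 °C then releases 15 by dehydrochlorination, the classical thermal entry to vinylketenes. The cascade through 16, 17 and 18 rejoins the route at 19.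

**Step 4.** Addition of the chelated, ester-flanked phenoxide to an α-branched bromoacrylate may be slow, and the temperature then needed may erode the bromide or the silyl ether. The step also inherits any shortfall of step 3, namely elimination towards the silyloxymethyl arm or a mixture of olefin isomers in 6.

The fallback avoids bromide 6 altogether and sets out from 2. Amine-catalysed oxa-Michael addition to methyl propiolate (DABCO, CH2Cl2) should give the (E)-3-aryloxyacrylate F3. Bromine addition gives the dibromide F4, and Et3N eliminates it to the α-bromo-β-aryloxyacrylate F5. Stille coupling of F5 with (tributylstannyl)methanol under Pd(PPh3)4 in dioxane at 90 °C installs the hydroxymethyl group with retention, giving alcohol F6. Silylation (TBSCl, imidazole) returns to the route at 7.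

**Step 6.** Dipolar cycloaddition of diazomethane to the conjugated double bond, or sluggish acylation by a vinylogous carbonate chloride that is also α-branched, could lower the return of 10.

The fallback replaces acylation by diazo transfer and sets out from 8. Coupling with N,O-dimethylhydroxylamine hydrochloride (EDC·HCl, iPr2NEt) gives the N-methoxy-N-methylamide F7. MeMgBr in THF at −78 °C gives the methyl ketone F8; the hindered ring A ester should not react. Enolisation with LiN(SiMe3)2 and trapping with 2,2,2-trifluoroethyl trifluoroacetate gives the trifluoroacetyl ketone F9. Detrifluoroacetylative diazo transfer with methanesulfonyl azide, Et3N and water in MeCN returns to the route at 10.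

**Step 10.** Site selectivity may be incomplete, with some alkylation of the chelated C-2 phenol. If alkylation is slow, the C-6′ phenoxide may instead attack the ring A ester to close a seven-membered lactone.

The fallback introduces the prenyl group while ring A is still masked and sets out from 19. Alkylation with 21 and K2CO3 in DMF gives the fully protected prenyl ether F10. Bu4NF buffered with AcOH in THF removes the silyl group to give the methoxymethyl ether F11. MgBr2·OEt2 in Et2O/CH2Cl2 at rt, which cleaves a methoxymethyl ether next to a chelating ester under conditions mild enough for a prenyl aryl ether, returns to the route at 22.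

## Further compounds

F1 | step 8 | (3Z)-3-{[(tert-butyldimethylsilyl)oxy]methyl}-4-[2-(methoxycarbonyl)-3-(methoxymethoxy)-5-methylphenoxy]but-3-enoic acid (aryloxy cis to the silyloxymethyl group) | COC(=O)c1c(OCOC)cc(C)cc1O/C=C(\CO[Si](C)(C)C(C)(C)C)CC(=O)O
F2 | step 8 | (3Z)-3-{[(tert-butyldimethylsilyl)oxy]methyl}-4-[2-(methoxycarbonyl)-3-(methoxymethoxy)-5-methylphenoxy]but-3-enoyl chloride | COC(=O)c1c(OCOC)cc(C)cc1O/C=C(\CO[Si](C)(C)C(C)(C)C)CC(Cl)=O
F3 | step 4 | methyl 2-{[(1E)-3-methoxy-3-oxoprop-1-en-1-yl]oxy}-6-(methoxymethoxy)-4-methylbenzoate | COC(=O)c1c(OCOC)cc(C)cc1O/C=C/C(=O)OC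
F4 | step 4 | methyl 2-(1,2-dibromo-3-methoxy-3-oxopropoxy)-6-(methoxymethoxy)-4-methylbenzoate (mixture of diastereomers, not isolated) | COC(=O)c1c(OCOC)cc(C)cc1OC(Br)C(Br)C(=O)OC
F5 | step 4 | methyl 2-{[(1Z)-2-bromo-3-methoxy-3-oxoprop-1-en-1-yl]oxy}-6-(methoxymethoxy)-4-methylbenzoate | COC(=O)c1c(OCOC)cc(C)cc1O/C=C(\Br)C(=O)OC
F6 | step 4 | methyl 2-{[(1E)-2-(hydroxymethyl)-3-methoxy-3-oxoprop-1-en-1-yl]oxy}-6-(methoxymethoxy)-4-methylbenzoate | COC(=O)c1c(OCOC)cc(C)cc1O/C=C(\CO)C(=O)OC
F7 | step 6 | methyl 2-{[(1E)-2-{[(tert-butyldimethylsilyl)oxy]methyl}-3-[methoxy(methyl)amino]-3-oxoprop-1-en-1-yl]oxy}-6-(methoxymethoxy)-4-methylbenzoate | COC(=O)c1c(OCOC)cc(C)cc1O/C=C(\CO[Si](C)(C)C(C)(C)C)C(=O)N(C)OC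
F8 | step 6 | methyl 2-{[(1E)-2-{[(tert-butyldimethylsilyl)oxy]methyl}-3-oxobut-1-en-1-yl]oxy}-6-(methoxymethoxy)-4-methylbenzoate | COC(=O)c1c(OCOC)cc(C)cc1O/C=C(\CO[Si](C)(C)C(C)(C)C)C(C)=O
F9 | step 6 | methyl 2-{[(1E)-2-{[(tert-butyldimethylsilyl)oxy]methyl}-6,6,6-trifluoro-3,5-dioxohex-1-en-1-yl]oxy}-6-(methoxymethoxy)-4-methylbenzoate | COC(=O)c1c(OCOC)cc(C)cc1O/C=C(\CO[Si](C)(C)C(C)(C)C)C(=O)CC(=O)C(F)(F)F
F10 | step 10 | methyl 2-{2-{[(tert-butyldimethylsilyl)oxy]methyl}-4-methoxy-6-[(3-methylbut-2-en-1-yl)oxy]phenoxy}-6-(methoxymethoxy)-4-methylbenzoate | COC(=O)c1c(OCOC)cc(C)cc1Oc1c(CO[Si](C)(C)C(C)(C)C)cc(OC)cc1OCC=C(C)C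
F11 | step 10 | methyl 2-{2-(hydroxymethyl)-4-methoxy-6-[(3-methylbut-2-en-1-yl)oxy]phenoxy}-6-(methoxymethoxy)-4-methylbenzoate | COC(=O)c1c(OCOC)cc(C)cc1Oc1c(CO)cc(OC)cc1OCC=C(C)C
A1 | alternative 1 | methyl 2-[2-(dimethoxymethyl)-6-hydroxy-4-methoxyphenoxy]-6-hydroxy-4-methylbenzoate | COC(=O)c1c(O)cc(C)cc1Oc1c(C(OC)OC)cc(OC)cc1O
A2 | alternative 1 | methyl 2-hydroxy-6-{[(3E)-4-methoxy-2-oxopent-3-en-1-yl]oxy}-4-methylbenzoate | COC(=O)c1c(O)cc(C)cc1OCC(=O)/C=C(\C)OC
A3 | alternative 2 | 2-{2-{[(tert-butyldimethylsilyl)oxy]methyl}-4-methoxy-6-[(3-methylbut-2-en-1-yl)oxy]phenoxy}-6-(methoxymethoxy)-4-methylbenzoic acid | COCOc1cc(C)cc(Oc2c(CO[Si](C)(C)C(C)(C)C)cc(OC)cc2OCC=C(C)C)c1C(=O)O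
A4 | alternative 2 | 3-(methoxymethoxy)-5-methyl-2-(trimethylsilyl)phenyl trifluoromethanesulfonate | COCOc1cc(C)cc(OS(=O)(=O)C(F)(F)F)c1[Si](C)(C)C
A5 | alternative 2 | 3-(methoxymethoxy)-5-methylbenzyne | COCOC1=CC(C)=CC#C1
A6 | alternative 2 | 2-{[(tert-butyldimethylsilyl)oxy]methyl}-4-methoxy-6-[(3-methylbut-2-en-1-yl)oxy]phenol | Oc1c(CO[Si](C)(C)C(C)(C)C)cc(OC)cc1OCC=C(C)C
A7 | alternative 2 | carbon dioxide | O=C=O
A8 | alternative 3 | methyl 2-{2-{[(tert-butyldimethylsilyl)oxy]methyl}-4-methoxy-6-[(3-methylbut-2-en-1-yl)oxy]phenoxy}-6-hydroxy-4-methylbenzoate | COC(=O)c1c(O)cc(C)cc1Oc1c(CO[Si](C)(C)C(C)(C)C)cc(OC)cc1OCC=C(C)C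
A9 | alternative 3 | 1,1-bis(trimethylsilyloxy)-3-methylbuta-1,3-diene | C=C(C)C=C(O[Si](C)(C)C)O[Si](C)(C)C
A10 | alternative 3 | methyl 3-{2-{[(tert-butyldimethylsilyl)oxy]methyl}-4-methoxy-6-[(3-methylbut-2-en-1-yl)oxy]phenoxy}prop-2-ynoate | COC(=O)C#COc1c(CO[Si](C)(C)C(C)(C)C)cc(OC)cc1OCC=C(C)C
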